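**Retrosynthetic overview**

1. The only ring to build is the tetronic acid (the 3-furyl ring is bought as 3-bromofuran); it is closed last, by lactonisation of a γ-hydroxy-β-keto ester.
2. Key C–C bond: C3–C4 of the tetronic acid, made by an intermolecular crossed Claisen condensation of the lithium enolate of methyl propionate with the full-length (S)-α-silyloxy methyl ester 32.
3. Ester 32 comes from a Suzuki–Miyaura coupling (C7′–C8′ of the diene) of (E)-alkenyl iodide 18 with (E)-alkenylboronate 31.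
4. Iodide 18 comes from (S)-citronellol (C2′ methyl centre): propargylation, Negishi carboalumination/iodination, alkene to acid, Evans–Davis hydroxylation (C5 centre).
5. Boronate 31 comes from an Evans allylation (C10′ centre), B-alkyl Suzuki coupling with 3-bromofuran, Ohira–Bestmann alkynylation and hydroboration.

Assumption: side-chain locants C1′–C13′ run from the tetronic acid outwards, and only species that persist in the flask between additions (organometallics, enolates, the mixed anhydride, one-pot intermediates) are numbered as non-isolated intermediates.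

**Route**

Step 1
Reactants: 1 (S)-citronellol
Product: 2 (6S)-8-iodo-2,6-dimethyloct-2-ene
Conditions: I2, PPh3, imidazole, CH2Cl2, 0 °C → rt
Reagents that add atoms: iodine, II
Why: Appel-type iodination replaces the primary OH by SN2 at CH2, so the remote stereocentre and the trisubstituted alkene are untouched.

Step 2
Reactants: 2 (6S)-8-iodo-2,6-dimethyloct-2-ene; 3 1-(trimethylsilyl)propyne
Product: 5 [(6R)-6,10-dimethylundec-9-en-1-yn-1-yl]trimethylsilane, via (trimethylsilyl)propargyllithium 4 (not isolated)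
Conditions: 3, n-BuLi, THF, −78 → −20 °C; then 2, DMPU, −78 °C → rt
Reagents that add atoms: none
Why: The silyl-blocked propargyllithium alkylates the unhindered primary iodide by SN2 at its CH2 terminus (propargyl anion alkylation); the descriptor changes to R only through CIP priorities.

Step 3
Reactants: 5 [(6R)-6,10-dimethylundec-9-en-1-yn-1-yl]trimethylsilane
Product: 6 (6R)-6,10-dimethylundec-9-en-1-yne
Conditions: K2CO3 (cat.), MeOH, rt
Reagents that add atoms: none
Why: Methoxide-mediated protodesilylation cleaves only the alkynyl C–Si bond of this otherwise inert hydrocarbon.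

Step 4
Reactants: 6 (6R)-6,10-dimethylundec-9-en-1-yne
Product: 8 (1E,6R)-1-iodo-2,6,10-trimethylundeca-1,9-diene, via alkenyldimethylalane 7 (not isolated)
Conditions: Me3Al, Cp2ZrCl2 (0.25 equiv), CH2Cl2, 0 °C → rt; then I2, THF, −30 → 0 °C
Reagents that add atoms: trimethylaluminium, C[Al](C)C; iodine, II
Why: Negishi Zr-catalysed carboalumination adds Me and Al syn across the terminal alkyne with Me at the internal carbon (the trisubstituted alkene is inert), and iodinolysis with retention fixes the (E)-iodoalkene.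

Step 5
Reactants: 8 (1E,6R)-1-iodo-2,6,10-trimethylundeca-1,9-diene
Product: 10 (4R,8E)-9-iodo-4,8-dimethylnon-8-enal, via vicinal diol 9 (not isolated)
Conditions: OsO4 (2 mol %), NMO, acetone/H2O, 0 °C → rt; then NaIO4, rt
Reagents that add atoms: N-methylmorpholine N-oxide (oxygen relayed by catalytic OsO4), C[N+]1([O-])CCOCC1; water, O
Why: Upjohn dihydroxylation selects the electron-rich isopropylidene alkene over the iodine-deactivated alkenyl iodide, and periodate (Malaprade) glycol cleavage releases the aldehyde.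

Step 6
Reactants: 10 (4R,8E)-9-iodo-4,8-dimethylnon-8-enal
Product: 11 (4R,8E)-9-iodo-4,8-dimethylnon-8-enoic acid
Conditions: NaClO2, NaH2PO4, 2-methyl-2-butene, t-BuOH/H2O, 0 °C → rt
Reagents that add atoms: sodium chlorite, [Na+].[O-]Cl=O
Why: Pinnick oxidation converts the aldehyde to the acid under buffered conditions while the alkene scavenger traps HOCl, protecting the alkenyl iodide.

Step 7
Reactants: 11 (4R,8E)-9-iodo-4,8-dimethylnon-8-enoic acid; 12 (S)-4-benzyloxazolidin-2-one
Product: 14 (4S)-4-benzyl-3-[(4R,8E)-9-iodo-4,8-dimethylnon-8-enoyl]oxazolidin-2-one, via mixed pivalic anhydride 13 (not isolated)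
Conditions: PivCl, Et3N, THF, −20 °C; then 12, LiCl, −20 °C → rt
Reagents that add atoms: none
Why: Mixed-anhydride N-acylation of the Evans auxiliary, in which the oxazolidinone attacks the less hindered acyl carbon of the pivalic anhydride.

Step 8
Reactants: 14 (4S)-4-benzyl-3-[(4R,8E)-9-iodo-4,8-dimethylnon-8-enoyl]oxazolidin-2-one
Product: 16 (4S)-4-benzyl-3-[(2S,4R,8E)-2-hydroxy-9-iodo-4,8-dimethylnon-8-enoyl]oxazolidin-2-one, via sodium Z-enolate of the imide 15 (not isolated)
Conditions: NaHMDS, THF, −78 °C; 2-(phenylsulfonyl)-3-phenyloxaziridine, −78 °C; AcOH quench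
Reagents that add atoms: 2-(phenylsulfonyl)-3-phenyloxaziridine (Davis reagent), O=S(=O)(c1ccccc1)N1OC1c1ccccc1
Why: Evans–Davis enolate hydroxylation, in which the chelated sodium (Z)-enolate is oxygenated on the face opposite the benzyl group, setting C2 as (S) (the future C5 of the tetronic acid), typically ≥95:5 dr.

Step 9
Reactants: 16 (4S)-4-benzyl-3-[(2S,4R,8E)-2-hydroxy-9-iodo-4,8-dimethylnon-8-enoyl]oxazolidin-2-one
Product: 17 methyl (2S,4R,8E)-2-hydroxy-9-iodo-4,8-dimethylnon-8-enoate
Conditions: MeMgBr, MeOH (gives MeOMgBr), 0 °C; then 1 M HCl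
Reagents that add atoms: methanol, CO
Why: Magnesium-chelation-assisted transesterification at the exocyclic imide carbonyl releases the auxiliary without epimerising the α-hydroxy centre.

Step 10
Reactants: 17 methyl (2S,4R,8E)-2-hydroxy-9-iodo-4,8-dimethylnon-8-enoate
Product: 18 methyl (2S,4R,8E)-2-[(tert-butyldimethylsilyl)oxy]-9-iodo-4,8-dimethylnon-8-enoate
Conditions: TBSOTf, 2,6-lutidine, CH2Cl2, 0 °C
Reagents that add atoms: tert-butyldimethylsilyl triflate, CC(C)(C)[Si](C)(C)OS(=O)(=O)C(F)(F)F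
Why: O-silylation masks the carbinol as a base-stable ether for the coupling and Claisen steps without touching the stereocentre.

Step 11
Reactants: 19 (R)-4-benzyl-3-propionyloxazolidin-2-one; 20 allyl iodide
Product: 22 (4R)-4-benzyl-3-[(2S)-2-methylpent-4-enoyl]oxazolidin-2-one, via sodium Z-enolate of the propionimide 21 (not isolated)
Conditions: NaHMDS, THF, −78 °C; then 20, −78 → −45 °C
Reagents that add atoms: none
Why: Evans asymmetric alkylation, in which the chelated sodium (Z)-enolate is allylated opposite the benzyl group of the (R)-auxiliary, setting the (S) methyl centre (future C10′) at about 98:2 dr.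

Step 12
Reactants: 22 (4R)-4-benzyl-3-[(2S)-2-methylpent-4-enoyl]oxazolidin-2-one
Product: 23 (2S)-2-methylpent-4-en-1-ol
Conditions: LiBH4, MeOH (1 equiv), Et2O, 0 °C; aq. NaOH work-up (product is volatile)
Reagents that add atoms: none
Why: Reductive cleavage of the imide by LiBH4 gives the primary alcohol without touching the α-stereocentre or the alkene.

Step 13
Reactants: 23 (2S)-2-methylpent-4-en-1-ol
Product: 24 tert-butyl{[(2S)-2-methylpent-4-en-1-yl]oxy}diphenylsilane
Conditions: TBDPSCl, imidazole, CH2Cl2, rt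
Reagents that add atoms: tert-butyl(chloro)diphenylsilane, CC(C)(C)[Si](Cl)(c1ccccc1)c1ccccc1
Why: Silyl protection of the primary alcohol makes the material non-volatile and compatible with the borane and palladium chemistry.

Step 14
Reactants: 24 tert-butyl{[(2S)-2-methylpent-4-en-1-yl]oxy}diphenylsilane; 25 3-bromofuran
Product: 27 tert-butyl{[(2S)-5-(furan-3-yl)-2-methylpentyl]oxy}diphenylsilane, via B-alkyl-9-BBN borane 26 (not isolated)
Conditions: 9-BBN, THF, 0 °C → rt; then 25, Pd(dppf)Cl2·CH2Cl2 (5 mol %), AsPh3, Cs2CO3, DMF/H2O, rt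
Reagents that add atoms: none
Why: Anti-Markovnikov hydroboration followed by B-alkyl Suzuki–Miyaura coupling forms the sp3–sp2 bond to the furan at carbons remote from the stereocentre.

Step 15
Reactants: 27 tert-butyl{[(2S)-5-(furan-3-yl)-2-methylpentyl]oxy}diphenylsilane
Product: 28 (2S)-5-(furan-3-yl)-2-methylpentan-1-ol
Conditions: TBAF, THF, rt
Reagents that add atoms: none
Why: Fluoride cleaves the Si–O bond selectively and leaves the furan untouched.

Step 16
Reactants: 28 (2S)-5-(furan-3-yl)-2-methylpentan-1-ol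
Product: 29 (2S)-5-(furan-3-yl)-2-methylpentanal
Conditions: Dess–Martin periodinane, NaHCO3, CH2Cl2, 0 °C → rt (used crude)
Reagents that add atoms: none
Why: Buffered Dess–Martin oxidation gives the α-branched aldehyde without epimerisation and tolerates the furan.

Step 17
Reactants: 29 (2S)-5-(furan-3-yl)-2-methylpentanal
Product: 30 3-[(4S)-4-methylhex-5-yn-1-yl]furan
Conditions: dimethyl (1-diazo-2-oxopropyl)phosphonate, K2CO3, MeOH, 0 °C → rt
Reagents that add atoms: dimethyl (1-diazo-2-oxopropyl)phosphonate, COP(=O)(OC)C(=[N+]=[N-])C(C)=O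
Why: Ohira–Bestmann (Seyferth–Gilbert) homologation converts the aldehyde into the terminal alkyne under mild carbonate conditions that normally preserve an α-methyl stereocentre.

Step 18
Reactants: 30 3-[(4S)-4-methylhex-5-yn-1-yl]furan
Product: 31 2-[(1E,3S)-6-(furan-3-yl)-3-methylhex-1-en-1-yl]-4,4,5,5-tetramethyl-1,3,2-dioxaborolane
Conditions: pinacolborane, Cp2Zr(H)Cl (10 mol %), Et3N (10 mol %), neat, 60 °C
Reagents that add atoms: pinacolborane, CC1(C)OBOC1(C)C
Why: Zirconium-catalysed syn hydroboration of the terminal alkyne places boron at the terminus and gives only the (E)-alkenylboronate.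

Step 19
Reactants: 18 methyl (2S,4R,8E)-2-[(tert-butyldimethylsilyl)oxy]-9-iodo-4,8-dimethylnon-8-enoate; 31 2-[(1E,3S)-6-(furan-3-yl)-3-methylhex-1-en-1-yl]-4,4,5,5-tetramethyl-1,3,2-dioxaborolane
Product: 32 methyl (2S,4R,8E,10E,12S)-2-[(tert-butyldimethylsilyl)oxy]-15-(furan-3-yl)-4,8,12-trimethylpentadeca-8,10-dienoate
Conditions: Pd(dppf)Cl2·CH2Cl2 (5 mol %), AsPh3, Cs2CO3, DMF/THF/H2O, rt, degassed
Reagents that add atoms: none
Why: Suzuki–Miyaura sp2–sp2 coupling proceeds with retention of both alkene geometries to give the (E,E)-diene, and the mild carbonate base at rt spares the ester, silyl ether and stereocentres.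

Step 20
Reactants: 32 methyl (2S,4R,8E,10E,12S)-2-[(tert-butyldimethylsilyl)oxy]-15-(furan-3-yl)-4,8,12-trimethylpentadeca-8,10-dienoate; 33 methyl propionate
Product: 35 methyl (4S,6R,10E,12E,14S)-4-[(tert-butyldimethylsilyl)oxy]-17-(furan-3-yl)-2,6,10,14-tetramethyl-3-oxoheptadeca-10,12-dienoate (C2 epimers), via lithium enolate of methyl propionate 34 (not isolated)
Conditions: 33 (3.2 equiv), LDA (3.0 equiv), THF, −78 °C; then 32, −78 → −30 °C; AcOH quench
Reagents that add atoms: none
Why: Crossed Claisen condensation, in which the propionate enolate adds to the ester carbonyl of 32 (its single hindered α-H makes it acceptor only), methoxide leaves, and deprotonation of the β-keto ester by a second equivalent of enolate drives the reaction; C4 is untouched and the C2 mixture is erased in the next step.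

Step 21
Reactants: 35 methyl (4S,6R,10E,12E,14S)-4-[(tert-butyldimethylsilyl)oxy]-17-(furan-3-yl)-2,6,10,14-tetramethyl-3-oxoheptadeca-10,12-dienoate
Product: 37 (5S)-5-[(2R,6E,8E,10S)-13-(furan-3-yl)-2,6,10-trimethyltrideca-6,8-dien-1-yl]-4-hydroxy-3-methylfuran-2(5H)-one, via desilylated hydroxy keto ester 36 (not isolated)
Conditions: TBAF (2.5 equiv), THF, 0 °C → rt; then 1 M HCl to pH 2–3, 0 °C
Reagents that add atoms: none
Why: Fluoride desilylation frees the γ-alkoxide, which lactonises 5-exo-trig onto the methyl ester to give the stable tetronate anion (protonated on work-up); C3 becomes sp2 and C5 keeps its (S) configuration.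

**Compound list**

1 | (S)-citronellol, (3S)-3,7-dimethyloct-6-en-1-ol | CC(C)=CCC[C@H](C)CCO | starting material
2 | (6S)-8-iodo-2,6-dimethyloct-2-ene | CC(C)=CCC[C@H](C)CCI | intermediate
3 | 1-(trimethylsilyl)propyne | CC#C[Si](C)(C)C | starting material
4 | [3-(trimethylsilyl)prop-2-yn-1-yl]lithium | [Li]CC#C[Si](C)(C)C | intermediate (not isolated)
5 | [(6R)-6,10-dimethylundec-9-en-1-yn-1-yl]trimethylsilane | CC(C)=CCC[C@H](C)CCCC#C[Si](C)(C)C | intermediate
6 | (6R)-6,10-dimethylundec-9-en-1-yne | CC(C)=CCC[C@H](C)CCCC#C | intermediate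
7 | [(1E,6R)-2,6,10-trimethylundeca-1,9-dien-1-yl]dimethylalane | CC(C)=CCC[C@H](C)CCC/C(C)=C/[Al](C)C | intermediate (not isolated)
8 | (1E,6R)-1-iodo-2,6,10-trimethylundeca-1,9-diene | CC(C)=CCC[C@H](C)CCC/C(C)=C/I | intermediate
9 | (6R,10E)-11-iodo-2,6,10-trimethylundec-10-ene-2,3-diol (C3 epimers) | CC(C)(O)C(O)CC[C@H](C)CCC/C(C)=C/I | intermediate (not isolated)
10 | (4R,8E)-9-iodo-4,8-dimethylnon-8-enal | O=CCC[C@H](C)CCC/C(C)=C/I | intermediate
11 | (4R,8E)-9-iodo-4,8-dimethylnon-8-enoic acid | OC(=O)CC[C@H](C)CCC/C(C)=C/I | intermediate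
12 | (S)-4-benzyloxazolidin-2-one | O=C1N[C@@H](Cc2ccccc2)CO1 | starting material
13 | (4R,8E)-9-iodo-4,8-dimethylnon-8-enoic pivalic anhydride | CC(C)(C)C(=O)OC(=O)CC[C@H](C)CCC/C(C)=C/I | intermediate (not isolated)
14 | (4S)-4-benzyl-3-[(4R,8E)-9-iodo-4,8-dimethylnon-8-enoyl]oxazolidin-2-one | O=C(CC[C@H](C)CCC/C(C)=C/I)N1[C@@H](Cc2ccccc2)COC1=O | intermediate
15 | sodium (Z)-enolate of 14 | [Na+].[O-]/C(=C\C[C@H](C)CCC/C(C)=C/I)N1[C@@H](Cc2ccccc2)COC1=O | intermediate (not isolated)
16 | (4S)-4-benzyl-3-[(2S,4R,8E)-2-hydroxy-9-iodo-4,8-dimethylnon-8-enoyl]oxazolidin-2-one | O=C([C@@H](O)C[C@H](C)CCC/C(C)=C/I)N1[C@@H](Cc2ccccc2)COC1=O | intermediate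
17 | methyl (2S,4R,8E)-2-hydroxy-9-iodo-4,8-dimethylnon-8-enoate | COC(=O)[C@@H](O)C[C@H](C)CCC/C(C)=C/I | intermediate
18 | methyl (2S,4R,8E)-2-[(tert-butyldimethylsilyl)oxy]-9-iodo-4,8-dimethylnon-8-enoate | COC(=O)[C@@H](O[Si](C)(C)C(C)(C)C)C[C@H](C)CCC/C(C)=C/I | intermediate
19 | (R)-4-benzyl-3-propionyloxazolidin-2-one | CCC(=O)N1[C@H](Cc2ccccc2)COC1=O | starting material
20 | allyl iodide | C=CCI | starting material
21 | sodium (Z)-enolate of 19 | [Na+].C/C=C(\[O-])N1[C@H](Cc2ccccc2)COC1=O | intermediate (not isolated)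
22 | (4R)-4-benzyl-3-[(2S)-2-methylpent-4-enoyl]oxazolidin-2-one | C=CC[C@H](C)C(=O)N1[C@H](Cc2ccccc2)COC1=O | intermediate
23 | (2S)-2-methylpent-4-en-1-ol | OC[C@@H](C)CC=C | intermediate
24 | tert-butyl{[(2S)-2-methylpent-4-en-1-yl]oxy}diphenylsilane | CC(C)(C)[Si](c1ccccc1)(c1ccccc1)OC[C@@H](C)CC=C | intermediate
25 | 3-bromofuran | Brc1ccoc1 | starting material
26 | 9-{(4S)-5-[(tert-butyldiphenylsilyl)oxy]-4-methylpentyl}-9-borabicyclo[3.3.1]nonane | CC(C)(C)[Si](c1ccccc1)(c1ccccc1)OC[C@@H](C)CCCB1C2CCCC1CCC2 | intermediate (not isolated)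
27 | tert-butyl{[(2S)-5-(furan-3-yl)-2-methylpentyl]oxy}diphenylsilane | CC(C)(C)[Si](c1ccccc1)(c1ccccc1)OC[C@@H](C)CCCc1ccoc1 | intermediate
28 | (2S)-5-(furan-3-yl)-2-methylpentan-1-ol | OC[C@@H](C)CCCc1ccoc1 | intermediate
29 | (2S)-5-(furan-3-yl)-2-methylpentanal | O=C[C@@H](C)CCCc1ccoc1 | intermediate
30 | 3-[(4S)-4-methylhex-5-yn-1-yl]furan | C#C[C@@H](C)CCCc1ccoc1 | intermediate
31 | 2-[(1E,3S)-6-(furan-3-yl)-3-methylhex-1-en-1-yl]-4,4,5,5-tetramethyl-1,3,2-dioxaborolane | CC1(C)OB(/C=C/[C@@H](C)CCCc2ccoc2)OC1(C)C | intermediate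
32 | methyl (2S,4R,8E,10E,12S)-2-[(tert-butyldimethylsilyl)oxy]-15-(furan-3-yl)-4,8,12-trimethylpentadeca-8,10-dienoate | COC(=O)[C@@H](O[Si](C)(C)C(C)(C)C)C[C@H](C)CCC/C(C)=C/C=C/[C@@H](C)CCCc1ccoc1 | intermediate
33 | methyl propionate | CCC(=O)OC | starting material
34 | lithium enolate of methyl propionate (geometry immaterial) | [Li+].CC=C([O-])OC | intermediate (not isolated)
35 | methyl (4S,6R,10E,12E,14S)-4-[(tert-butyldimethylsilyl)oxy]-17-(furan-3-yl)-2,6,10,14-tetramethyl-3-oxoheptadeca-10,12-dienoate (C2 epimers) | COC(=O)C(C)C(=O)[C@@H](O[Si](C)(C)C(C)(C)C)C[C@H](C)CCC/C(C)=C/C=C/[C@@H](C)CCCc1ccoc1 | intermediate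
36 | methyl (4S,6R,10E,12E,14S)-17-(furan-3-yl)-4-hydroxy-2,6,10,14-tetramethyl-3-oxoheptadeca-10,12-dienoate (C2 epimers) | COC(=O)C(C)C(=O)[C@@H](O)C[C@H](C)CCC/C(C)=C/C=C/[C@@H](C)CCCc1ccoc1 | intermediate (not isolated)
37 | (5S)-5-[(2R,6E,8E,10S)-13-(furan-3-yl)-2,6,10-trimethyltrideca-6,8-dien-1-yl]-4-hydroxy-3-methylfuran-2(5H)-one | CC1=C(O)[C@H](C[C@H](C)CCC/C(C)=C/C=C/[C@@H](C)CCCc2ccoc2)OC1=O | target

**Totals**

Total step count: 21 (one-pot sequences counted as one step).
Longest linear sequence: 13 steps (steps 1–10, then 19, 20, 21, from (S)-citronellol). The furan branch is 8 steps (11–18) before the union.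

**Three steps most likely to fail, with fallbacks**

Step 20 (crossed Claisen on a hindered α-silyloxy ester). The risk is sluggish addition or partial epimerisation at C4 if enolisation of 32 competes. The fallback replaces the Claisen by an intermolecular aldol followed by oxidation. It sets out from 32: DIBAL-H (CH2Cl2, −78 °C) gives (2S,4R,8E,10E,12S)-2-[(tert-butyldimethylsilyl)oxy]-15-(furan-3-yl)-4,8,12-trimethylpentadeca-8,10-dienal F1. This aldehyde takes up the same lithium enolate 34 at −78 °C to give methyl (4S,6R,10E,12E,14S)-4-[(tert-butyldimethylsilyl)oxy]-17-(furan-3-yl)-3-hydroxy-2,6,10,14-tetramethylheptadeca-10,12-dienoate F2 (C2/C3 diastereomers, irrelevant). Buffered Dess–Martin oxidation of the new carbinol brings the material back to the route at 35.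

Step 21 (one-pot desilylation and lactonisation). The risk is that the β-keto ester sits as its enolate under TBAF, so its ester is a poor acceptor and the ring may close slowly or C5 may erode. The fallback closes the ring by C-acylation (Dieckmann) instead of O-acylation. It sets out from 32: HF·pyridine (THF/pyridine, 0 °C → rt) gives methyl (2S,4R,8E,10E,12S)-15-(furan-3-yl)-2-hydroxy-4,8,12-trimethylpentadeca-8,10-dienoate F3. Propionic anhydride, Et3N and DMAP (CH2Cl2) give methyl (2S,4R,8E,10E,12S)-15-(furan-3-yl)-4,8,12-trimethyl-2-(propanoyloxy)pentadeca-8,10-dienoate F4. LiHMDS (2.2 equiv, THF, −78 → 0 °C) then acid work-up gives the tetronic acid directly, rejoining the route at 37.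

Step 17 (Ohira–Bestmann on an α-branched aldehyde). The risk is partial epimerisation of the C2 methyl centre of 29 in K2CO3/MeOH. The fallback is a Corey–Fuchs sequence with no base in contact with the aldehyde. It sets out from 29: CBr4, PPh3 and 2,6-lutidine (CH2Cl2, 0 °C) give 3-[(4S)-6,6-dibromo-4-methylhex-5-en-1-yl]furan F5. n-BuLi (2.1 equiv, THF, −78 °C) followed by water converts it by bromine–lithium exchange and 1,2-shift into the alkyne, rejoining the route at 30.

**Further compounds**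

F1 | step 20 | (2S,4R,8E,10E,12S)-2-[(tert-butyldimethylsilyl)oxy]-15-(furan-3-yl)-4,8,12-trimethylpentadeca-8,10-dienal | O=C[C@@H](O[Si](C)(C)C(C)(C)C)C[C@H](C)CCC/C(C)=C/C=C/[C@@H](C)CCCc1ccoc1
F2 | step 20 | methyl (4S,6R,10E,12E,14S)-4-[(tert-butyldimethylsilyl)oxy]-17-(furan-3-yl)-3-hydroxy-2,6,10,14-tetramethylheptadeca-10,12-dienoate | COC(=O)C(C)C(O)[C@@H](O[Si](C)(C)C(C)(C)C)C[C@H](C)CCC/C(C)=C/C=C/[C@@H](C)CCCc1ccoc1
F3 | step 21 | methyl (2S,4R,8E,10E,12S)-15-(furan-3-yl)-2-hydroxy-4,8,12-trimethylpentadeca-8,10-dienoate | COC(=O)[C@@H](O)C[C@H](C)CCC/C(C)=C/C=C/[C@@H](C)CCCc1ccoc1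
F4 | step 21 | methyl (2S,4R,8E,10E,12S)-15-(furan-3-yl)-4,8,12-trimethyl-2-(propanoyloxy)pentadeca-8,10-dienoate | COC(=O)[C@@H](OC(=O)CC)C[C@H](C)CCC/C(C)=C/C=C/[C@@H](C)CCCc1ccoc1
F5 | step 17 | 3-[(4S)-6,6-dibromo-4-methylhex-5-en-1-yl]furan | BrC(Br)=C[C@@H](C)CCCc1ccoc1
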